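**Retrosynthetic overview**

1. Rings: A = methoxy ring, B = para-linked ring, C = phenol ring, D = meta-linked ring. The strategy rests on ring D: it carries only the ring C ether oxygen (C1) and the CH2CH2 bridge to ring A (C3), meta to each other with no activating group. This is the oxygen/carbon pattern of C3 and C5 of a 5-substituted cyclohexane-1,3-dione.
2. Target ⇒ ring C benzyl ether ⇒ macrocyclic 3-aryloxycyclohex-2-enone, by C=O reduction, water-free dehydration and dehydrogenation of ring D.
3. Key disconnection: the ring C O–ring D C bond of the 19-membered ring ⇒ seco 3-chlorocyclohex-2-enone with a free ring C phenol (intramolecular vinylogous acyl substitution).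
4. Ring D surrogate ⇒ (E)-enone + diethyl malonate (Michael–Claisen annulation, decarboxylation, deoxychlorination); enone ⇒ ring A propanoate by ester reduction and Wittig olefination.
5. Ring B–ring C bridge ⇒ Wittig/diimide; ring A–O–ring B ⇒ SNAr with 4-fluorobenzaldehyde. Ring order: A, B, C are bought; ring D carbocycle in step 10, macrocycle in step 13, ring D aromatic in step 16.

Key step: step 13

Remark on the chemistry: the target has no stereocentre; the sp3 centres of the ring D surrogate are carried as racemates or diastereomer mixtures and vanish on aromatisation. Below, Ar = 3-(4-{2-[4-(benzyloxy)-3-(methoxymethoxy)phenyl]ethyl}phenoxy)-4-methoxyphenyl (rings A, B, C with the benzyl and MOM ethers on ring C).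

**Route**

Step 1
Reactants: 1 3-(3-hydroxy-4-methoxyphenyl)propanoic acid
Product: 2 methyl 3-(3-hydroxy-4-methoxyphenyl)propanoate
Conditions: MeOH, H2SO4 (cat.), reflux
Reagents that add atoms: methanol, CO
Why: Fischer esterification under acid catalysis in excess methanol converts only the carboxylic acid; the phenol is not etherified.

Step 2
Reactants: 2 methyl 3-(3-hydroxy-4-methoxyphenyl)propanoate; 3 4-fluorobenzaldehyde
Product: 4 methyl 3-[3-(4-formylphenoxy)-4-methoxyphenyl]propanoate
Conditions: K2CO3, dry DMF, 130 °C
Reagents that add atoms: none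
Why: Nucleophilic aromatic substitution (SNAr): the phenoxide of 2 adds para to the formyl group of 3, which stabilises the Meisenheimer intermediate, and fluoride leaves; the methyl ester tolerates dry carbonate.

Step 3
Reactants: 4 methyl 3-[3-(4-formylphenoxy)-4-methoxyphenyl]propanoate
Product: 5 methyl 3-{3-[4-(hydroxymethyl)phenoxy]-4-methoxyphenyl}propanoate
Conditions: NaBH4, MeOH/THF, 0 °C
Reagents that add atoms: none
Why: Borohydride reduction is chemoselective for the aryl aldehyde over the methyl ester at 0 °C.

Step 4
Reactants: 5 methyl 3-{3-[4-(hydroxymethyl)phenoxy]-4-methoxyphenyl}propanoate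
Product: 6 {4-[2-methoxy-5-(3-methoxy-3-oxopropyl)phenoxy]benzyl}triphenylphosphonium bromide
Conditions: Ph3P·HBr, MeCN, reflux
Reagents that add atoms: triphenylphosphine hydrobromide, [Br-].[PH+](c1ccccc1)(c1ccccc1)c1ccccc1
Why: One-pot phosphonium salt formation: HBr converts the benzylic alcohol, activated by the para aryloxy group, into the bromide, which triphenylphosphine captures by SN2 quaternisation; ester and diaryl ether are inert.

Step 5
Reactants: 7 4-(benzyloxy)-3-hydroxybenzaldehyde
Product: 8 4-(benzyloxy)-3-(methoxymethoxy)benzaldehyde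
Conditions: MOMCl, iPr2NEt, CH2Cl2, 0 °C to rt
Reagents that add atoms: chloromethyl methyl ether, COCCl
Why: O-alkylation of the phenol with the reactive α-chloro ether gives the MOM acetal, which is stable to the basic, reducing and nucleophilic steps up to step 11 and is orthogonal to the benzyl ether.

Step 6
Reactants: 6 the ring A/B phosphonium bromide; 8 4-(benzyloxy)-3-(methoxymethoxy)benzaldehyde
Product: 9 methyl 3-[3-(4-{2-[4-(benzyloxy)-3-(methoxymethoxy)phenyl]ethenyl}phenoxy)-4-methoxyphenyl]propanoate (E/Z mixture)
Conditions: K2CO3, 18-crown-6 (cat.), CH2Cl2, reflux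
Reagents that add atoms: none
Why: Wittig olefination: the semi-stabilised benzylic ylide formed from 6 under solid–liquid phase transfer condenses with aldehyde 8; the E/Z mixture does not matter because the double bond is saturated next.

Step 7
Reactants: 9 the stilbene ester (E/Z mixture)
Product: 10 methyl 3-[3-(4-{2-[4-(benzyloxy)-3-(methoxymethoxy)phenyl]ethyl}phenoxy)-4-methoxyphenyl]propanoate (Ar-CH2CH2CO2Me)
Conditions: TsNHNH2 (excess), NaOAc, DME/H2O, reflux
Reagents that add atoms: none
Why: Diimide reduction: diimide from the sulfonyl hydrazide transfers two hydrogens in a concerted syn fashion to the nonpolar stilbene C=C only, so the benzyl ether (at risk under catalytic hydrogenation), the MOM acetal and the ester survive.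

Step 8
Reactants: 10 Ar-CH2CH2CO2Me
Product: 11 3-Ar-propanal (Ar-CH2CH2CHO)
Conditions: iBu2AlH (1.1 equiv), toluene, −78 °C; MeOH, then aq KNaC4H4O6
Reagents that add atoms: none
Why: Partial reduction of the methyl ester with one hydride equivalent at −78 °C stops at the aluminium hemiacetal, which releases the aldehyde only on work-up.

Step 9
Reactants: 11 3-Ar-propanal; 12 1-(triphenylphosphoranylidene)propan-2-one
Product: 13 (E)-6-Ar-hex-3-en-2-one
Conditions: CH2Cl2, rt to 40 °C
Reagents that add atoms: none
Why: Wittig olefination with a ketone-stabilised ylide gives the (E)-enone; no base is present, so the enolisable aldehyde does not self-condense.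

Step 10
Reactants: 13 (E)-6-Ar-hex-3-en-2-one; 14 diethyl malonate
Product: 18 5-(2-Ar-ethyl)cyclohexane-1,3-dione, via Michael adduct 15 (not isolated), via cyclic keto ester 16 (not isolated), via keto acid 17 (not isolated)
Conditions: NaOEt, EtOH, reflux; then aq KOH, reflux; then aq HCl to pH 3–4, 70 °C
Reagents that add atoms: none
Why: Michael addition of sodiomalonate to the enone, intramolecular Claisen (Dieckmann-type) condensation of the methyl ketone onto an ester, saponification and decarboxylation of the β-keto acid is the classical route from alk-3-en-2-ones to 5-substituted cyclohexane-1,3-diones; acidifying only to pH 3–4 should decarboxylate while keeping the MOM acetal, and the product is achiral.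

Step 11
Reactants: 18 5-(2-Ar-ethyl)cyclohexane-1,3-dione
Product: 19 racemic 3-chloro-5-(2-Ar-ethyl)cyclohex-2-en-1-one
Conditions: Ph3PCl2, Et3N, MeCN, rt
Reagents that add atoms: dichlorotriphenylphosphorane, ClP(Cl)(c1ccccc1)(c1ccccc1)c1ccccc1
Why: Deoxychlorination of a 1,3-dione: the enol oxygen is activated as an oxyphosphonium salt, chloride adds to the β-carbon and triphenylphosphine oxide is expelled; the two carbonyls of 18 are enantiotopic, so one constitutional isomer forms as a racemate, and the amine buffer protects the MOM acetal.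

Step 12
Reactants: 19 racemic 3-chloro-5-(2-Ar-ethyl)cyclohex-2-en-1-one
Product: 20 racemic 5-[2-(3-{4-[2-(4-benzyloxy-3-hydroxyphenyl)ethyl]phenoxy}-4-methoxyphenyl)ethyl]-3-chlorocyclohex-2-en-1-one (seco chloroenone with free ring C hydroxyl)
Conditions: CF3CO2H/CH2Cl2 (1:5) with a few equiv H2O, 0 °C to rt; pH 7 phosphate buffer quench
Reagents that add atoms: none
Why: Acid-catalysed hydrolysis of the MOM acetal frees the ring C hydroxyl; the aryl benzyl ether and the β-chloroenone tolerate cold trifluoroacetic acid, and the neutral phenol does not add to the chloroenone without base.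

Step 13
Reactants: 20 the seco chloroenone with free ring C hydroxyl
Product: 21 racemic macrocyclic 3-aryloxycyclohex-2-enone (ring C oxygen bonded to C3 of the cyclohexenone; 19-membered ring; ring C still O-benzylated)
Conditions: Cs2CO3 (3 equiv), dry DMF, 60 °C; syringe-pump addition of 20 over 12 h, final concentration about 1 mM
Reagents that add atoms: none
Why: Cs2CO3 deprotonates the ring C phenol, the phenoxide adds in conjugate fashion to the chlorine-bearing carbon of the chloroenone and the enolate expels chloride (addition–elimination, vinylogous acyl substitution). The closest known reaction is the intermolecular formation of 3-aryloxycyclohex-2-enones from phenols and 3-chlorocyclohex-2-enones under carbonate base. The 19-membered ring closes end to end in a 19-exo-trig addition of oxygen to the sp2 carbon, followed by loss of chloride; the half-chair surrogate, with two sp3 carbons between the reacting carbon and the bridge, should bend more easily than a flat arene. No stereocentre is created; C5 of the cyclohexenone stays racemic and is erased on aromatisation. The step needs substitution at the chlorine-bearing carbon over carbonyl addition, O- over C-attack of the phenoxide, and intra- over intermolecular reaction. These are secured by the reversibility of carbonyl addition against irreversible chloride loss, by the caesium phenoxide in a dipolar aprotic solvent, and by the low stationary concentration from slow addition.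

Step 14
Reactants: 21 the macrocyclic 3-aryloxycyclohex-2-enone
Product: 22 macrocyclic 3-aryloxycyclohex-2-en-1-ol (mixture of racemic diastereomers)
Conditions: iBu2AlH, CH2Cl2, −78 °C; aq KNaC4H4O6 work-up, crude product used at once
Reagents that add atoms: none
Why: 1,2-Hydride addition to the carbonyl of the vinylogous ester (the first half of a Stork–Danheiser sequence) gives the allylic alcohol; the carbinol centre forms without control and is erased two steps later, and the basic tartrate work-up avoids the acid that would hydrolyse the enol ether.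

Step 15
Reactants: 22 the macrocyclic 3-aryloxycyclohex-2-en-1-ol
Product: 24 racemic macrocyclic 1-aryloxycyclohexa-1,3-diene, via allylic mesylate 23 (not isolated)
Conditions: MsCl, Et3N (4 equiv), dry CH2Cl2, −20 °C to rt
Reagents that add atoms: none
Why: Dehydration via the allylic mesylate (E1-type elimination): the aryloxy group stabilises the allyl cation and triethylamine removes the C6 proton to give the conjugated dienol ether in a water-free medium, so the hydrolytic Stork–Danheiser pathway that would expel the ring C phenol is shut off; a 2-aryloxy-1,3-diene regioisomer, if formed, gives the same arene in step 16.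

Step 16
Reactants: 24 the macrocyclic 1-aryloxycyclohexa-1,3-diene
Product: 25 O-benzyl ether of the target (ring D aromatic)
Conditions: DDQ (1.1 equiv), toluene, 0 °C to rt
Reagents that add atoms: none
Why: Dehydrogenative aromatisation with DDQ: hydride abstraction from a ring CH next to the diene gives an aryloxy-stabilised cyclohexadienyl cation that loses a proton, which should be much faster than oxidation of the benzyl ether or the bibenzyl methylenes; the last stereocentre disappears.

Step 17
Reactants: 25 O-benzyl ether of the target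
Product: 26 CNP0132125.0 (target)
Conditions: H2 (1 atm), Pd/C (10 wt% palladium on carbon), EtOAc/EtOH, rt
Reagents that add atoms: none
Why: Catalytic hydrogenolysis cleaves the benzylic C–O bond to release the ring C phenol; the diaryl ethers, the methyl ether and the saturated bridges are inert.

**Compound list**

1 | 3-(3-hydroxy-4-methoxyphenyl)propanoic acid | COc1ccc(CCC(=O)O)cc1O | starting material
2 | methyl 3-(3-hydroxy-4-methoxyphenyl)propanoate | COC(=O)CCc1ccc(OC)c(O)c1 | intermediate
3 | 4-fluorobenzaldehyde | O=Cc1ccc(F)cc1 | starting material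
4 | methyl 3-[3-(4-formylphenoxy)-4-methoxyphenyl]propanoate | COC(=O)CCc1ccc(OC)c(Oc2ccc(C=O)cc2)c1 | intermediate
5 | methyl 3-{3-[4-(hydroxymethyl)phenoxy]-4-methoxyphenyl}propanoate | COC(=O)CCc1ccc(OC)c(Oc2ccc(CO)cc2)c1 | intermediate
6 | {4-[2-methoxy-5-(3-methoxy-3-oxopropyl)phenoxy]benzyl}triphenylphosphonium bromide | COC(=O)CCc1ccc(OC)c(Oc2ccc(C[P+](c3ccccc3)(c3ccccc3)c3ccccc3)cc2)c1.[Br-] | intermediate
7 | 4-(benzyloxy)-3-hydroxybenzaldehyde | O=Cc1ccc(OCc2ccccc2)c(O)c1 | starting material
8 | 4-(benzyloxy)-3-(methoxymethoxy)benzaldehyde | COCOc1cc(C=O)ccc1OCc1ccccc1 | intermediate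
9 | methyl 3-[3-(4-{2-[4-(benzyloxy)-3-(methoxymethoxy)phenyl]ethenyl}phenoxy)-4-methoxyphenyl]propanoate, E/Z mixture | COC(=O)CCc1ccc(OC)c(Oc2ccc(C=Cc3ccc(OCc4ccccc4)c(OCOC)c3)cc2)c1 | intermediate
10 | methyl 3-[3-(4-{2-[4-(benzyloxy)-3-(methoxymethoxy)phenyl]ethyl}phenoxy)-4-methoxyphenyl]propanoate | COC(=O)CCc1ccc(OC)c(Oc2ccc(CCc3ccc(OCc4ccccc4)c(OCOC)c3)cc2)c1 | intermediate
11 | 3-[3-(4-{2-[4-(benzyloxy)-3-(methoxymethoxy)phenyl]ethyl}phenoxy)-4-methoxyphenyl]propanal | O=CCCc1ccc(OC)c(Oc2ccc(CCc3ccc(OCc4ccccc4)c(OCOC)c3)cc2)c1 | intermediate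
12 | 1-(triphenylphosphoranylidene)propan-2-one | CC(=O)C=P(c1ccccc1)(c1ccccc1)c1ccccc1 | starting material
13 | (E)-6-Ar-hex-3-en-2-one | CC(=O)/C=C/CCc1ccc(OC)c(Oc2ccc(CCc3ccc(OCc4ccccc4)c(OCOC)c3)cc2)c1 | intermediate
14 | diethyl malonate | CCOC(=O)CC(=O)OCC | starting material
15 | diethyl 2-(1-Ar-5-oxohexan-3-yl)propanedioate, racemic Michael adduct | CCOC(=O)C(C(=O)OCC)C(CC(C)=O)CCc1ccc(OC)c(Oc2ccc(CCc3ccc(OCc4ccccc4)c(OCOC)c3)cc2)c1 | intermediate (not isolated)
16 | ethyl 2-(2-Ar-ethyl)-4,6-dioxocyclohexane-1-carboxylate, racemic, present as its sodium enolate | CCOC(=O)C1C(CCc2ccc(OC)c(Oc3ccc(CCc4ccc(OCc5ccccc5)c(OCOC)c4)cc3)c2)CC(=O)CC1=O | intermediate (not isolated)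
17 | 2-(2-Ar-ethyl)-4,6-dioxocyclohexane-1-carboxylic acid, racemic | OC(=O)C1C(CCc2ccc(OC)c(Oc3ccc(CCc4ccc(OCc5ccccc5)c(OCOC)c4)cc3)c2)CC(=O)CC1=O | intermediate (not isolated)
18 | 5-(2-Ar-ethyl)cyclohexane-1,3-dione | O=C1CC(=O)CC(CCc2ccc(OC)c(Oc3ccc(CCc4ccc(OCc5ccccc5)c(OCOC)c4)cc3)c2)C1 | intermediate
19 | racemic 3-chloro-5-(2-Ar-ethyl)cyclohex-2-en-1-one | COc1ccc(CCC2CC(=O)C=C(Cl)C2)cc1Oc1ccc(CCc2ccc(OCc3ccccc3)c(OCOC)c2)cc1 | intermediate
20 | racemic seco chloroenone with free ring C hydroxyl | COc1ccc(CCC2CC(=O)C=C(Cl)C2)cc1Oc1ccc(CCc2ccc(OCc3ccccc3)c(O)c2)cc1 | intermediate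
21 | racemic macrocyclic 3-aryloxycyclohex-2-enone | COc1ccc2cc1Oc1ccc(cc1)CCc1ccc(OCc3ccccc3)c(c1)OC1=CC(=O)CC(C1)CC2 | intermediate
22 | macrocyclic 3-aryloxycyclohex-2-en-1-ol, mixture of racemic diastereomers | COc1ccc2cc1Oc1ccc(cc1)CCc1ccc(OCc3ccccc3)c(c1)OC1=CC(O)CC(C1)CC2 | intermediate
23 | macrocyclic allylic mesylate, mixture of racemic diastereomers | COc1ccc2cc1Oc1ccc(cc1)CCc1ccc(OCc3ccccc3)c(c1)OC1=CC(OS(C)(=O)=O)CC(C1)CC2 | intermediate (not isolated)
24 | racemic macrocyclic 1-aryloxycyclohexa-1,3-diene | COc1ccc2cc1Oc1ccc(cc1)CCc1ccc(OCc3ccccc3)c(c1)OC1=CC=CC(C1)CC2 | intermediate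
25 | O-benzyl ether of the target | COc1ccc2cc1Oc1ccc(cc1)CCc1ccc(OCc3ccccc3)c(c1)Oc1cccc(c1)CC2 | intermediate
26 | CNP0132125.0 | COc1ccc2cc1Oc1ccc(cc1)CCc1ccc(O)c(c1)Oc1cccc(c1)CC2 | target

**Step count**

Total: 17 steps. Longest linear sequence: 16 steps (steps 1–4 and 6–17, from acid 1); step 5 is a one-step branch.

**Steps most likely to fail**

1. Step 13. Intermolecular substitution (oligomerisation) may outrun end-to-end closure of the 19-membered ring, or the strained transition state may be too slow. Fallback: aromatise ring D before ring closure and form the same C–O bond by a copper-mediated Ullmann coupling. It sets out from dione 18. Ph3PBr2/Et3N in MeCN should give the racemic 3-bromo-5-(2-Ar-ethyl)cyclohex-2-en-1-one F1. Luche reduction (NaBH4, CeCl3·7H2O, MeOH, −20 °C) should give the bromo allylic alcohol F2. Mesylation and elimination (MsCl, Et3N, then DBU) should give the 1-bromocyclohexa-1,3-diene F3, and DDQ in toluene the meta-bromoarene with the MOM ether F4. Trifluoroacetic acid in CH2Cl2 should free the bromo phenol F5. Intramolecular Ullmann diaryl ether formation (CuCl, 2,2,6,6-tetramethylheptane-3,5-dione, Cs2CO3, NMP, 120 °C, slow addition) would then close the macrocycle and return to the route at 25.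

2. Step 15. Ionisation of the aryloxy allylic alcohol may be followed by capture of water or chloride and expulsion of the ring C phenoxide (ring opening by allylic transposition) instead of proton loss. Fallback: keep the carbonyl oxygen through aromatisation and remove it afterwards. It sets out from 21. Kinetic α′-deprotonation with LiN(iPr)2 in THF at −78 °C and PhSeCl should give the 6-phenylselanyl ketone F6. Oxidation with H2O2/pyridine in CH2Cl2 at 0 °C triggers selenoxide syn-elimination, and the resulting 2,5-dienone tautomerises to the macrocyclic 3-aryloxy-5-alkylphenol F7. Tf2O/pyridine should give the aryl triflate F8. Reductive cleavage of the C–OTf bond with Pd(OAc)2, 1,3-bis(diphenylphosphino)propane, HCO2H and Et3N in DMF at 80 °C (zerovalent palladium formed in the flask) returns to the route at 25, replacing steps 14–16.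

3. Step 12. The vinyl chloride may be lost by acid-mediated hydrolysis back to the dione, or the freed phenol may substitute intermolecularly during unmasking and isolation. Fallback: change the protecting group before the chloride is installed and unmask in the cyclisation flask. It sets out from 18. Aqueous HCl in THF at 50 °C should give the phenol dione F9. TBSCl/imidazole in DMF, with a mild aqueous work-up that hydrolyses the silyl enol ether of the dione, should give the aryl silyl ether dione F10. (COCl)2 with catalytic DMF in CH2Cl2 at 0 °C should give the silyl-protected chloroenone F11. Slow addition of F11 to CsF in DMF at 60 °C generates the phenoxide of 20 in the flask, which closes the ring and returns to the route at 21.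

**Further compounds**

F1 | step 13 | racemic 3-bromo-5-(2-Ar-ethyl)cyclohex-2-en-1-one | COc1ccc(CCC2CC(=O)C=C(Br)C2)cc1Oc1ccc(CCc2ccc(OCc3ccccc3)c(OCOC)c2)cc1
F2 | step 13 | 3-bromo-5-(2-Ar-ethyl)cyclohex-2-en-1-ol, mixture of racemic diastereomers | COc1ccc(CCC2CC(O)C=C(Br)C2)cc1Oc1ccc(CCc2ccc(OCc3ccccc3)c(OCOC)c2)cc1
F3 | step 13 | racemic 1-bromo-5-(2-Ar-ethyl)cyclohexa-1,3-diene | COc1ccc(CCC2C=CC=C(Br)C2)cc1Oc1ccc(CCc2ccc(OCc3ccccc3)c(OCOC)c2)cc1
F4 | step 13 | 1-bromo-3-(2-Ar-ethyl)benzene (MOM ether on ring C) | COc1ccc(CCc2cccc(Br)c2)cc1Oc1ccc(CCc2ccc(OCc3ccccc3)c(OCOC)c2)cc1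
F5 | step 13 | seco meta-bromoarene with free ring C hydroxyl | COc1ccc(CCc2cccc(Br)c2)cc1Oc1ccc(CCc2ccc(OCc3ccccc3)c(O)c2)cc1
F6 | step 15 | macrocyclic 3-aryloxy-6-(phenylselanyl)cyclohex-2-enone, mixture of racemic diastereomers | COc1ccc2cc1Oc1ccc(cc1)CCc1ccc(OCc3ccccc3)c(c1)OC1=CC(=O)C([Se]c3ccccc3)C(C1)CC2
F7 | step 15 | macrocyclic phenol (ring D aromatic, extra hydroxyl meta to both substituents) | COc1ccc2cc1Oc1ccc(cc1)CCc1ccc(OCc3ccccc3)c(c1)Oc1cc(O)cc(c1)CC2
F8 | step 15 | macrocyclic aryl triflate | COc1ccc2cc1Oc1ccc(cc1)CCc1ccc(OCc3ccccc3)c(c1)Oc1cc(OS(=O)(=O)C(F)(F)F)cc(c1)CC2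
F9 | step 12 | seco dione with free ring C hydroxyl | COc1ccc(CCC2CC(=O)CC(=O)C2)cc1Oc1ccc(CCc2ccc(OCc3ccccc3)c(O)c2)cc1
F10 | step 12 | seco dione with ring C tert-butyldimethylsilyl ether | COc1ccc(CCC2CC(=O)CC(=O)C2)cc1Oc1ccc(CCc2ccc(OCc3ccccc3)c(O[Si](C)(C)C(C)(C)C)c2)cc1
F11 | step 12 | racemic seco chloroenone with ring C tert-butyldimethylsilyl ether | COc1ccc(CCC2CC(=O)C=C(Cl)C2)cc1Oc1ccc(CCc2ccc(OCc3ccccc3)c(O[Si](C)(C)C(C)(C)C)c2)cc1
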